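**Retrosynthetic overview**

1. Target 17 ⇒ Z-δ-hydroxy enoate 16: the only ring (the dihydropyranone, atoms O1, C2–C6) is opened at O1–C2 and is closed last, by lactonisation on global desilylation (step 11).
2. Key disconnection: C3=C4 (Z-olefination of an aldehyde at C4) together with C5–C6 (acetaldehyde aldol) ⇒ β-silyloxy aldehyde 13, vinyl ether 3 and a phosphonoacetate, joined in one flask (step 10).
3. Enabling feature: oxygen sits on every second carbon from C6' to ring atom C6 in an all-syn array, and ring atom C4 lies two carbons beyond the C6 oxygen. C4 is therefore the carbonyl carbon of an acetaldehyde aldol adduct, and the cis C3=C4 bond inside the six-membered ring is what a Z-olefination of that aldehyde delivers.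
4. 13 ⇒ 11 by two earlier additions of the same vinyl ether 3 (C4', then C2'); the Si(SiMe3)3 group on each β-oxygen relays the configuration of C6' down the chain.
5. 11 ⇒ dodecanal 4 by two catalyst-controlled allylations (C10', then C6') separated by a linear hydroformylation.

Key step: step 10

Numbering and abbreviations: lactone ring O1, C2 (C=O), C3, C4, C5, C6; side chain C1'–C21' counted from C6. Si* = Si(SiMe3)3, tris(trimethylsilyl)silyl; OTBS = OSiMe2tBu.

Assumption: the 1,3-induction exerted by a β-OSi* group in HN(SO2CF3)2-catalysed Mukaiyama aldol additions of 3 is taken to be syn, the sense documented for this silyl group.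

**Route**

Step 1
Reactants: 1 tetrahydrofuran
Product: 3 (ethenyloxy)tris(trimethylsilyl)silane, via lithium ethenolate 2 (not isolated)
Conditions: n-BuLi, THF, rt; then (Me3Si)3SiCl, 0 °C → rt
Reagents that add atoms: chlorotris(trimethylsilyl)silane, C[Si](C)(C)[Si](Cl)([Si](C)(C)C)[Si](C)(C)C
Why: α-Lithiated THF undergoes the known cycloreversion to ethylene and the lithium enolate of acetaldehyde, and O-silylation of this enolate with the chlorosilane should give the silyl enol ether free of aldehyde self-condensation products.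

Step 2
Reactants: 4 dodecanal
Product: 5 (4S)-pentadec-1-en-4-ol
Conditions: allylSnBu3, (R)-BINOL (10 mol%), Ti(OiPr)4 (10 mol%), 4 Å MS, CH2Cl2, −20 °C; aq. NaHCO3 work-up
Reagents that add atoms: allyltributylstannane, C=CC[Sn](CCCC)(CCCC)CCCC
Why: Keck asymmetric allylation, in which the BINOL–titanium Lewis acid activates the aldehyde and the (R)-ligand is expected to direct allyl transfer to the Re face, setting C10' as S.

Step 3
Reactants: 5 (4S)-pentadec-1-en-4-ol
Product: 6 tert-butyldimethyl{[(4S)-pentadec-1-en-4-yl]oxy}silane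
Conditions: TBSCl, imidazole, DMF, rt
Reagents that add atoms: tert-butyldimethylsilyl chloride, CC(C)(C)[Si](C)(C)Cl
Why: Imidazole-mediated silyl ether formation masks the C10' hydroxyl for all later steps without touching the stereocentre.

Step 4
Reactants: 6 tert-butyldimethyl{[(4S)-pentadec-1-en-4-yl]oxy}silane
Product: 7 (5S)-5-OTBS-hexadecanal
Conditions: CO/H2 (1:1, 10 bar), Rh(acac)(CO)2 (0.5 mol%), BIPHEPHOS (1 mol%), toluene, 60 °C
Reagents that add atoms: carbon monoxide, [C-]#[O+]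
Why: Rhodium–bisphosphite hydroformylation of a terminal alkene is strongly linear-selective and should add the one carbon that becomes C6' as an aldehyde, leaving the silyl ether and C10' unchanged.

Step 5
Reactants: 7 (5S)-5-OTBS-hexadecanal
Product: 8 (4R,8S)-8-OTBS-nonadec-1-en-4-ol
Conditions: allylSnBu3, (S)-BINOL (10 mol%), Ti(OiPr)4 (10 mol%), 4 Å MS, CH2Cl2, −20 °C; aq. NaHCO3 work-up
Reagents that add atoms: allyltributylstannane, C=CC[Sn](CCCC)(CCCC)CCCC
Why: Second Keck allylation, catalyst-controlled because the existing centre is five atoms away; the (S)-ligand is expected to direct allyl to the Si face, setting C6' as R.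

Step 6
Reactants: 8 (4R,8S)-8-OTBS-nonadec-1-en-4-ol
Product: 9 (4R,8S)-8-OTBS-4-(OSi*)nonadec-1-ene
Conditions: (Me3Si)3SiCl, Et3N, DMAP (cat.), CH2Cl2, rt
Reagents that add atoms: chlorotris(trimethylsilyl)silane, C[Si](C)(C)[Si](Cl)([Si](C)(C)C)[Si](C)(C)C
Why: DMAP-catalysed silylation of the secondary alcohol installs the bulky OSi* group that steers the aldol additions of steps 8–10 and is removed with the other silyl ethers at the end.

Step 7
Reactants: 9 (4R,8S)-8-OTBS-4-(OSi*)nonadec-1-ene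
Product: 11 (3R,7S)-7-OTBS-3-(OSi*)octadecanal, via vicinal diol 10 (not isolated)
Conditions: K2OsO4·2H2O (2 mol%), NaIO4, 2,6-lutidine, dioxane/H2O (3:1), rt
Reagents that add atoms: sodium periodate, [Na+].[O-]I(=O)(=O)=O
Why: Lemieux–Johnson oxidative cleavage (dihydroxylation, then periodate glycol cleavage) removes the terminal CH2 and should give the β-silyloxy aldehyde, with lutidine buffering the medium against β-elimination.

Step 8
Reactants: 11 (3R,7S)-7-OTBS-3-(OSi*)octadecanal; 3 (ethenyloxy)tris(trimethylsilyl)silane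
Product: 12 (3R,5R,9S)-9-OTBS-3,5-bis(OSi*)icosanal
Conditions: 3 (1.05 equiv), HN(SO2CF3)2 (0.5 mol%), CH2Cl2, −78 → −40 °C; Et3N quench
Reagents that add atoms: none
Why: Mukaiyama aldol addition with silyl transfer, in which the silylated imide formed from HN(SO2CF3)2 activates the aldehyde, 3 attacks through an open transition state and the Si* group ends on the new alkoxide oxygen; the bulky β-OSi* group at C6' is expected to direct 1,3-syn attack and so set C4', and the more hindered adduct should not compete for the single equivalent of 3.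

Step 9
Reactants: 12 (3R,5R,9S)-9-OTBS-3,5-bis(OSi*)icosanal; 3 (ethenyloxy)tris(trimethylsilyl)silane
Product: 13 (3R,5R,7R,11S)-11-OTBS-3,5,7-tris(OSi*)docosanal
Conditions: 3 (1.05 equiv), HN(SO2CF3)2 (0.5 mol%), CH2Cl2, −78 → −30 °C; Et3N quench
Reagents that add atoms: none
Why: Second Mukaiyama aldol addition of the same type, in which the β-OSi* centre C4' made in step 8 is expected to direct 1,3-syn attack and set C2', again giving a β-silyloxy aldehyde that is less electrophilic than its precursor.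

Step 10
Reactants: 13 (3R,5R,7R,11S)-11-OTBS-3,5,7-tris(OSi*)docosanal; 3 (ethenyloxy)tris(trimethylsilyl)silane
Product: 15 methyl (2Z,5S,7S,9R,11R,15S)-15-OTBS-5,7,9,11-tetrakis(OSi*)hexacos-2-enoate, via tetracosanal 14 (not isolated)
Conditions: 3 (1.05 equiv), HN(SO2CF3)2 (0.5 mol%), CH2Cl2, −78 → −30 °C; then cannulated into (CF3CH2O)2P(O)CH2CO2Me, KN(SiMe3)2, 18-crown-6, THF, −78 °C
Reagents that add atoms: methyl bis(2,2,2-trifluoroethyl)phosphonoacetate, COC(=O)CP(=O)(OCC(F)(F)F)OCC(F)(F)F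
Why: The silylated imide formed from HN(SO2CF3)2 and 3 activates aldehyde 13, vinyl ether 3 attacks through an open transition state and the Si* group passes to the new alkoxide oxygen, which forms C5–C6 and leaves aldehyde 14 with ring atom C4 as its carbonyl carbon, and the Still–Gennari olefination in the same flask then turns C4 into the Z C3=C4 double bond. The closest known reaction types are the Mukaiyama aldol addition of acetaldehyde-derived Si* enol ethers to β-silyloxy aldehydes and the one-pot trapping of the aldehyde adduct by a second carbon nucleophile. No ring closes here; the Z geometry made in this step is what lets O1 reach C2 in the lactonisation of step 11. The new stereocentre C6 is controlled by 1,3-induction from the β-OSi* centre C2', whose bulk is expected to favour the 1,3-syn adduct. The step needs mono-addition, syn facial selectivity and Z selectivity: adduct 14 carries one more bulky β-silyloxy group and should be less electrophilic than 13, which with one equivalent of 3 stops the aldol stage cleanly, and the trifluoroethyl phosphonate with a dissociated potassium counter-ion should give kinetic Z control at −78 °C.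

Step 11
Reactants: 15 methyl (2Z,5S,7S,9R,11R,15S)-15-OTBS-5,7,9,11-tetrakis(OSi*)hexacos-2-enoate
Product: 17 (6S)-6-[(2R,4R,6R,10S)-2,4,6,10-tetrahydroxyhenicosyl]-5,6-dihydro-2H-pyran-2-one, via pentahydroxy ester 16 (not isolated)
Conditions: HF·pyridine, THF/pyridine, 0 °C → rt; then TsOH·H2O (cat.), CH2Cl2, rt
Reagents that add atoms: none
Why: Fluoride-driven Si–O cleavage should free all five hydroxyls, and the C5 hydroxyl of 16, held next to the ester by the Z double bond, should close the six-membered lactone by acid-catalysed transesterification (6-exo-trig) while the acidic medium suppresses oxa-Michael addition of the C2' hydroxyl.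

**Compound list**

1 | tetrahydrofuran | C1CCOC1 | starting material
2 | lithium ethenolate | [Li+].[O-]C=C | intermediate (not isolated)
3 | (ethenyloxy)tris(trimethylsilyl)silane | C=CO[Si]([Si](C)(C)C)([Si](C)(C)C)[Si](C)(C)C | intermediate
4 | dodecanal | CCCCCCCCCCCC=O | starting material
5 | (4S)-pentadec-1-en-4-ol | CCCCCCCCCCC[C@H](O)CC=C | intermediate
6 | tert-butyldimethyl{[(4S)-pentadec-1-en-4-yl]oxy}silane | CCCCCCCCCCC[C@H](O[Si](C)(C)C(C)(C)C)CC=C | intermediate
7 | (5S)-5-OTBS-hexadecanal | CCCCCCCCCCC[C@H](O[Si](C)(C)C(C)(C)C)CCCC=O | intermediate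
8 | (4R,8S)-8-OTBS-nonadec-1-en-4-ol | CCCCCCCCCCC[C@H](O[Si](C)(C)C(C)(C)C)CCC[C@@H](O)CC=C | intermediate
9 | (4R,8S)-8-OTBS-4-(OSi*)nonadec-1-ene | CCCCCCCCCCC[C@H](O[Si](C)(C)C(C)(C)C)CCC[C@@H](O[Si]([Si](C)(C)C)([Si](C)(C)C)[Si](C)(C)C)CC=C | intermediate
10 | (4R,8S)-8-OTBS-4-(OSi*)nonadecane-1,2-diol (both C2 epimers) | CCCCCCCCCCC[C@H](O[Si](C)(C)C(C)(C)C)CCC[C@@H](O[Si]([Si](C)(C)C)([Si](C)(C)C)[Si](C)(C)C)CC(O)CO | intermediate (not isolated)
11 | (3R,7S)-7-OTBS-3-(OSi*)octadecanal | CCCCCCCCCCC[C@H](O[Si](C)(C)C(C)(C)C)CCC[C@@H](O[Si]([Si](C)(C)C)([Si](C)(C)C)[Si](C)(C)C)CC=O | intermediate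
12 | (3R,5R,9S)-9-OTBS-3,5-bis(OSi*)icosanal | CCCCCCCCCCC[C@H](O[Si](C)(C)C(C)(C)C)CCC[C@@H](O[Si]([Si](C)(C)C)([Si](C)(C)C)[Si](C)(C)C)C[C@@H](O[Si]([Si](C)(C)C)([Si](C)(C)C)[Si](C)(C)C)CC=O | intermediate
13 | (3R,5R,7R,11S)-11-OTBS-3,5,7-tris(OSi*)docosanal | CCCCCCCCCCC[C@H](O[Si](C)(C)C(C)(C)C)CCC[C@@H](O[Si]([Si](C)(C)C)([Si](C)(C)C)[Si](C)(C)C)C[C@@H](O[Si]([Si](C)(C)C)([Si](C)(C)C)[Si](C)(C)C)C[C@@H](O[Si]([Si](C)(C)C)([Si](C)(C)C)[Si](C)(C)C)CC=O | intermediate
14 | (3R,5R,7R,9R,13S)-13-OTBS-3,5,7,9-tetrakis(OSi*)tetracosanal | CCCCCCCCCCC[C@H](O[Si](C)(C)C(C)(C)C)CCC[C@@H](O[Si]([Si](C)(C)C)([Si](C)(C)C)[Si](C)(C)C)C[C@@H](O[Si]([Si](C)(C)C)([Si](C)(C)C)[Si](C)(C)C)C[C@@H](O[Si]([Si](C)(C)C)([Si](C)(C)C)[Si](C)(C)C)C[C@@H](O[Si]([Si](C)(C)C)([Si](C)(C)C)[Si](C)(C)C)CC=O | intermediate (not isolated)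
15 | methyl (2Z,5S,7S,9R,11R,15S)-15-OTBS-5,7,9,11-tetrakis(OSi*)hexacos-2-enoate | CCCCCCCCCCC[C@H](O[Si](C)(C)C(C)(C)C)CCC[C@@H](O[Si]([Si](C)(C)C)([Si](C)(C)C)[Si](C)(C)C)C[C@@H](O[Si]([Si](C)(C)C)([Si](C)(C)C)[Si](C)(C)C)C[C@@H](O[Si]([Si](C)(C)C)([Si](C)(C)C)[Si](C)(C)C)C[C@@H](O[Si]([Si](C)(C)C)([Si](C)(C)C)[Si](C)(C)C)C/C=C\C(=O)OC | intermediate
16 | methyl (2Z,5S,7S,9R,11R,15S)-5,7,9,11,15-pentahydroxyhexacos-2-enoate | CCCCCCCCCCC[C@H](O)CCC[C@@H](O)C[C@@H](O)C[C@@H](O)C[C@@H](O)C/C=C\C(=O)OC | intermediate (not isolated)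
17 | (6S)-6-[(2R,4R,6R,10S)-2,4,6,10-tetrahydroxyhenicosyl]-5,6-dihydro-2H-pyran-2-one | CCCCCCCCCCC[C@H](O)CCC[C@@H](O)C[C@@H](O)C[C@@H](O)C[C@@H]1CC=CC(=O)O1 | target

**Step count and risks**

Total step count: 11. Longest linear sequence: 10 steps (steps 2–11, from dodecanal 4); step 1 supplies vinyl ether 3 for steps 8, 9 and 10.

Most likely to fail, step 10. What may go wrong: erosion of the 1,3-syn facial bias at this most hindered aldol addition, β-elimination of the silyloxy group from aldehyde 14 under the basic olefination, or incomplete Z control. The fallback sets out from 13, sets C6 by catalyst control instead of relay and closes the ring by metathesis instead of olefination and lactonisation. Keck allylation of 13 with allylSnBu3, (S)-BINOL and Ti(OiPr)4 should give the homoallylic alcohol (4S,6S,8R,10R,14S)-14-OTBS-6,8,10-tris(OSi*)pentacos-1-en-4-ol F1. Acylation with acryloyl chloride, Et3N and DMAP gives the acrylate (4S,6S,8R,10R,14S)-14-OTBS-6,8,10-tris(OSi*)pentacos-1-en-4-yl prop-2-enoate F2. Ring-closing metathesis with second-generation Grubbs catalyst RuCl2(=CHPh)(H2IMes)(PCy3) in CH2Cl2 at 40 °C closes the ring at C3=C4 and gives the protected lactone (6S)-6-[(2S,4R,6R,10S)-10-OTBS-2,4,6-tris(OSi*)henicosyl]-5,6-dihydro-2H-pyran-2-one F3. HF·pyridine as in step 11 then brings the route back at 17.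

Second, step 11. What may go wrong: incomplete heterolytic Si–O cleavage at the four hindered Si* ethers, or, on forcing, acid-promoted conjugate addition of the freed C2' hydroxyl to C4. The fallback sets out from 15 and releases the Si* ethers photochemically, a cleavage mode documented for this silyl group that needs neither acid nor fluoride. Irradiation at 254 nm in CH2Cl2/MeOH should give the tetraol ester methyl (2Z,5S,7S,9R,11R,15S)-15-OTBS-5,7,9,11-tetrahydroxyhexacos-2-enoate F4; any E isomer formed under the lamp does not lactonise and is a loss. Catalytic TsOH in CH2Cl2 closes the lactone (6S)-6-[(2R,4R,6R,10S)-10-OTBS-2,4,6-trihydroxyhenicosyl]-5,6-dihydro-2H-pyran-2-one F5. Brief HF·pyridine treatment removes the single unhindered TBS ether and brings the route back at 17.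

Third, step 7. What may go wrong: oxidation of the Si–Si bonds of the Si* group by the K2OsO4/NaIO4 system, or β-elimination of the silyloxy group from the aldehyde in the aqueous medium. The fallback sets out from 7 and builds the aldehyde without any oxidant meeting the Si–Si bonds. Roskamp homologation with ethyl diazoacetate and SnCl2 (cat.) gives the β-keto ester ethyl (7S)-7-OTBS-3-oxooctadecanoate F6. Noyori hydrogenation with RuCl2[(R)-BINAP] and H2 in EtOH should set C6' and give ethyl (3R,7S)-7-OTBS-3-hydroxyoctadecanoate F7. Silylation with (Me3Si)3SiCl, Et3N and DMAP gives ethyl (3R,7S)-7-OTBS-3-(OSi*)octadecanoate F8. Reduction with iBu2AlH in CH2Cl2 at −78 °C brings the route back at 11.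

**Further compounds**

F1 | step 10 | (4S,6S,8R,10R,14S)-14-OTBS-6,8,10-tris(OSi*)pentacos-1-en-4-ol | CCCCCCCCCCC[C@H](O[Si](C)(C)C(C)(C)C)CCC[C@@H](O[Si]([Si](C)(C)C)([Si](C)(C)C)[Si](C)(C)C)C[C@@H](O[Si]([Si](C)(C)C)([Si](C)(C)C)[Si](C)(C)C)C[C@@H](O[Si]([Si](C)(C)C)([Si](C)(C)C)[Si](C)(C)C)C[C@@H](O)CC=C
F2 | step 10 | (4S,6S,8R,10R,14S)-14-OTBS-6,8,10-tris(OSi*)pentacos-1-en-4-yl prop-2-enoate | CCCCCCCCCCC[C@H](O[Si](C)(C)C(C)(C)C)CCC[C@@H](O[Si]([Si](C)(C)C)([Si](C)(C)C)[Si](C)(C)C)C[C@@H](O[Si]([Si](C)(C)C)([Si](C)(C)C)[Si](C)(C)C)C[C@@H](O[Si]([Si](C)(C)C)([Si](C)(C)C)[Si](C)(C)C)C[C@@H](OC(=O)C=C)CC=C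
F3 | step 10 | (6S)-6-[(2S,4R,6R,10S)-10-OTBS-2,4,6-tris(OSi*)henicosyl]-5,6-dihydro-2H-pyran-2-one | CCCCCCCCCCC[C@H](O[Si](C)(C)C(C)(C)C)CCC[C@@H](O[Si]([Si](C)(C)C)([Si](C)(C)C)[Si](C)(C)C)C[C@@H](O[Si]([Si](C)(C)C)([Si](C)(C)C)[Si](C)(C)C)C[C@@H](O[Si]([Si](C)(C)C)([Si](C)(C)C)[Si](C)(C)C)C[C@@H]1CC=CC(=O)O1
F4 | step 11 | methyl (2Z,5S,7S,9R,11R,15S)-15-OTBS-5,7,9,11-tetrahydroxyhexacos-2-enoate | CCCCCCCCCCC[C@H](O[Si](C)(C)C(C)(C)C)CCC[C@@H](O)C[C@@H](O)C[C@@H](O)C[C@@H](O)C/C=C\C(=O)OC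
F5 | step 11 | (6S)-6-[(2R,4R,6R,10S)-10-OTBS-2,4,6-trihydroxyhenicosyl]-5,6-dihydro-2H-pyran-2-one | CCCCCCCCCCC[C@H](O[Si](C)(C)C(C)(C)C)CCC[C@@H](O)C[C@@H](O)C[C@@H](O)C[C@@H]1CC=CC(=O)O1
F6 | step 7 | ethyl (7S)-7-OTBS-3-oxooctadecanoate | CCCCCCCCCCC[C@H](O[Si](C)(C)C(C)(C)C)CCCC(=O)CC(=O)OCC
F7 | step 7 | ethyl (3R,7S)-7-OTBS-3-hydroxyoctadecanoate | CCCCCCCCCCC[C@H](O[Si](C)(C)C(C)(C)C)CCC[C@@H](O)CC(=O)OCC
F8 | step 7 | ethyl (3R,7S)-7-OTBS-3-(OSi*)octadecanoate | CCCCCCCCCCC[C@H](O[Si](C)(C)C(C)(C)C)CCC[C@@H](O[Si]([Si](C)(C)C)([Si](C)(C)C)[Si](C)(C)C)CC(=O)OCC
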